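**Strategy.** The 20,7-lactone of the target is a 2-oxabicyclo[2.2.2]octene: the bridgeheads C7 and C10 are spanned by O–C20(=O), by C8=C9 of ring C and by C5–C6. This is the retron of a 2-benzopyran-3-one [4+2] adduct. In one operation an open-chain o-formyl arylacetic acid carrying a tethered (E)-enone is cyclodehydrated (carboxyl oxygen onto C7) to the pyranone, which adds the enone across C10/C7. This closes the lactone, ring A and ring B and sets C5, C6, C7 and C10. A C4–H stereocentre steers the facial sense and is later made quaternary by aldehyde methylation. The acetyl group becomes the 6α-hydroxyl by Baeyer–Villiger oxidation, and a trimethoxyarene is unmasked to the hydroxyquinone last.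

Key step: step 15

Remark: abietane numbering (C1–C20) is used for all atoms; formyl acid 17 is handled as its open-chain tautomer, so the lactone C7–O bond is first made in step 15.

Step 1
Reactants: 1 1,2,4-trimethoxybenzene
Product: 2 2-(2,3,6-trimethoxyphenyl)propan-2-ol
Conditions: n-BuLi, THF, 0 °C; then acetone, −78 °C to rt
Reagents that add atoms: acetone, CC(C)=O
Why: Directed ortho-lithiation should take place at C3 of 1, the position flanked by two methoxy groups, and the aryllithium adds to acetone (carbonyl 1,2-addition); no stereocentre is formed.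

Step 2
Reactants: 2 2-(2,3,6-trimethoxyphenyl)propan-2-ol
Product: 3 2-isopropyl-1,3,4-trimethoxybenzene
Conditions: Et3SiH, TFA, CH2Cl2, 0 °C to rt
Reagents that add atoms: none
Why: Ionic hydrogenation: TFA ionises the tertiary benzylic alcohol to a cation stabilised by two ortho methoxy groups, which Et3SiH reduces to the isopropyl group.

Step 3
Reactants: 3 2-isopropyl-1,3,4-trimethoxybenzene
Product: 4 3-isopropyl-2,4,5-trimethoxybenzaldehyde
Conditions: Cl2CHOMe, TiCl4, CH2Cl2, −10 °C; then H2O
Reagents that add atoms: dichloromethyl methyl ether, COC(Cl)Cl; water, O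
Why: Rieche formylation (electrophilic aromatic substitution) should go to C6 of 3, the only free position that is ortho to one methoxy group and para to another, whereas C5 is activated by a single methoxy group.

Step 4
Reactants: 4 3-isopropyl-2,4,5-trimethoxybenzaldehyde
Product: 5 1-(dimethoxymethyl)-3-isopropyl-2,4,5-trimethoxybenzene
Conditions: HC(OMe)3, TsOH (cat.), MeOH, rt
Reagents that add atoms: trimethyl orthoformate, COC(OC)OC
Why: Acid-catalysed acetalisation masks the aldehyde against organometallic reagents and supplies a second ortho-directing group.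

Step 5
Reactants: 5 1-(dimethoxymethyl)-3-isopropyl-2,4,5-trimethoxybenzene
Product: 6 1-(dimethoxymethyl)-2-iodo-5-isopropyl-3,4,6-trimethoxybenzene
Conditions: n-BuLi, TMEDA, Et2O, 0 °C; then I2, THF, −78 °C to rt
Reagents that add atoms: iodine, II
Why: Directed ortho-metalation removes the only ring hydrogen, which lies between the acetal and a methoxy group, and the aryllithium is trapped by iodine.

Step 6
Reactants: 6 1-(dimethoxymethyl)-2-iodo-5-isopropyl-3,4,6-trimethoxybenzene
Product: 7 tert-butyl 2-[2-(dimethoxymethyl)-4-isopropyl-3,5,6-trimethoxyphenyl]acetate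
Conditions: ClZnCH2CO2t-Bu (0.5 M in Et2O), Pd2(dba)3 (2.5 mol %), XPhos (10 mol %), THF, 65 °C
Reagents that add atoms: (2-tert-butoxy-2-oxoethyl)zinc chloride, CC(C)(C)OC(=O)C[Zn]Cl
Why: Negishi coupling of a Reformatsky reagent (palladium-catalysed α-arylation of an ester zinc enolate), in which the bulky biarylphosphine should allow oxidative addition and reductive elimination at the doubly ortho-substituted aryl iodide.

Step 7
Reactants: 8 (R)-4-benzyl-2-oxazolidinone; 9 5-bromopentanoyl chloride
Product: 10 (4R)-4-benzyl-3-(5-bromopentanoyl)-1,3-oxazolidin-2-one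
Conditions: n-BuLi, THF, −78 °C; then 9, −78 to 0 °C
Reagents that add atoms: none
Why: N-Acylation of the lithiated Evans oxazolidinone by the acid chloride, which is far more electrophilic than the primary bromide.

Step 8
Reactants: 10 (4R)-4-benzyl-3-(5-bromopentanoyl)-1,3-oxazolidin-2-one
Product: 11 (4R)-4-benzyl-3-[(2S)-2-[(benzyloxy)methyl]-5-bromopentanoyl]-1,3-oxazolidin-2-one
Conditions: TiCl4, i-Pr2NEt, CH2Cl2, 0 °C; then BnOCH2Cl, 0 °C
Reagents that add atoms: benzyl chloromethyl ether, ClCOCc1ccccc1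
Why: Evans asymmetric alkylation: the chelated (Z)-titanium enolate is attacked by the benzyloxymethyl electrophile on the face opposite to the benzyl group of the (R)-auxiliary, which sets the (S) centre that becomes C4.

Step 9
Reactants: 11 (4R)-4-benzyl-3-[(2S)-2-[(benzyloxy)methyl]-5-bromopentanoyl]-1,3-oxazolidin-2-one
Product: 12 (2R)-2-[(benzyloxy)methyl]-5-bromopentan-1-ol
Conditions: LiBH4, MeOH (1 equiv), THF, 0 °C
Reagents that add atoms: none
Why: Hydride reduction of the imide carbonyl (reductive removal of the auxiliary) should leave the α-stereocentre and the primary bromide untouched at 0 °C.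

Step 10
Reactants: 12 (2R)-2-[(benzyloxy)methyl]-5-bromopentan-1-ol
Product: 13 (2S)-2-[(benzyloxy)methyl]-5-bromopentanal
Conditions: Dess–Martin periodinane, NaHCO3, CH2Cl2, 0 °C
Reagents that add atoms: none
Why: Dess–Martin oxidation under buffered, non-basic conditions should give the α-branched aldehyde without epimerisation or β-elimination.

Step 11
Reactants: 13 (2S)-2-[(benzyloxy)methyl]-5-bromopentanal
Product: 14 {[(2R)-2-(3-bromopropyl)but-3-en-1-yl]oxy}methylbenzene
Conditions: Ph3PCH3Br, KHMDS, THF, −78 to 0 °C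
Reagents that add atoms: methyltriphenylphosphonium bromide, C[P+](c1ccccc1)(c1ccccc1)c1ccccc1.[Br-]
Why: Wittig methylenation with the non-stabilised ylide at low temperature should convert the aldehyde into the terminal alkene faster than enolisation can erode the stereocentre.

Step 12
Reactants: 7 tert-butyl 2-[2-(dimethoxymethyl)-4-isopropyl-3,5,6-trimethoxyphenyl]acetate; 14 {[(2R)-2-(3-bromopropyl)but-3-en-1-yl]oxy}methylbenzene
Product: 15 tert-butyl (6R)-6-[(benzyloxy)methyl]-2-[2-(dimethoxymethyl)-4-isopropyl-3,5,6-trimethoxyphenyl]oct-7-enoate (both C2 epimers)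
Conditions: LDA, THF/DMPU, −78 °C; then 14, −78 °C to rt
Reagents that add atoms: none
Why: SN2 alkylation of the lithium enolate of the arylacetate with the primary bromide joins the two fragments; the new centre at C2 of the ester (the future C10) forms as a mixture, which is of no consequence because it becomes sp2 in step 15.

Step 13
Reactants: 15 tert-butyl (6R)-6-[(benzyloxy)methyl]-2-[2-(dimethoxymethyl)-4-isopropyl-3,5,6-trimethoxyphenyl]oct-7-enoate
Product: 16 tert-butyl (6R,7E)-6-[(benzyloxy)methyl]-2-[2-(dimethoxymethyl)-4-isopropyl-3,5,6-trimethoxyphenyl]-9-oxodec-7-enoate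
Conditions: methyl vinyl ketone (5 equiv), second-generation Hoveyda–Grubbs catalyst (5 mol %), CH2Cl2, 40 °C
Reagents that add atoms: methyl vinyl ketone, CC(=O)C=C
Why: Olefin cross-metathesis between the monosubstituted alkene and the electron-poor partner should be selective for the cross product and give the (E)-enone under thermodynamic control.

Step 14
Reactants: 16 tert-butyl (6R,7E)-6-[(benzyloxy)methyl]-2-[2-(dimethoxymethyl)-4-isopropyl-3,5,6-trimethoxyphenyl]-9-oxodec-7-enoate
Product: 17 (6R,7E)-6-[(benzyloxy)methyl]-2-(2-formyl-4-isopropyl-3,5,6-trimethoxyphenyl)-9-oxodec-7-enoic acid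
Conditions: TFA, CH2Cl2, H2O (2 equiv), 0 °C to rt
Reagents that add atoms: water, O
Why: Acidolysis: the tert-butyl ester loses isobutene by an E1 pathway and the dimethyl acetal is hydrolysed, while the benzyl ether and the enone are stable to TFA.

Step 15
Reactants: 17 (6R,7E)-6-[(benzyloxy)methyl]-2-(2-formyl-4-isopropyl-3,5,6-trimethoxyphenyl)-9-oxodec-7-enoic acid
Product: 20 6α-acetyl-4α-[(benzyloxy)methyl]-11,12,14-trimethoxy-18,19-dinorabieta-8,11,13-trien-20,7β-olide, via acetoxy lactone 18 (not isolated), via 2-benzopyran-3-one 19 (not isolated)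
Conditions: Ac2O, toluene (0.01 M), 140 °C, sealed tube
Reagents that add atoms: none
Why: The carboxyl oxygen of 17 adds to the formyl carbon C7 (6-exo-trig, pseudo-acid formation), Ac2O acetylates the new lactol hydroxyl to give 18, and thermal 1,4-loss of acetic acid (C7–OAc, C10–H) gives the o-quinoid pyranone 19, so the C7–O lactone bond is made here from the acid oxygen. Compound 19 is a locked o-quinodimethane whose diene C7=C8–C9=C10 adds the tethered enone C5=C6 in an intramolecular Diels–Alder reaction (type 1, four-atom tether) that forms C10–C5 and C7–C6 and restores the benzene ring; the closest known reaction type is the acetic anhydride cyclodehydration of o-formylphenylacetic acids to 2-benzopyran-3-ones with Diels–Alder trapping in the same flask, intramolecular variants included. Ring B is the new cyclohexene of the [4+2] event, ring A is the six-membered tether ring closed by the C5–C10 bond through a chair-like exo (trans-fusing) transition state, and the lactone is the bridge that the pyranone ring becomes. C7 and C10 are bridgeheads and can only be syn; C5 follows from the exo tether (C4 toward the lactone bridge, H5 anti to C20, as in o-quinodimethane cyclisations that give trans-fused rings), C6 from the (E)-alkene geometry with the acetyl group endo under the arene, and the absolute sense from C4, whose CH2OBn group sits equatorial and away from the lactone carbonyl. The step needs regiocontrol, which the tether enforces (C5 to C10, not to C7), and facial control, which the equatorial preference at C4 together with the matched endo-acetyl and exo-tether preferences should secure; high dilution suppresses dimerisation of 19.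

Step 16
Reactants: 20 6α-acetyl-4α-[(benzyloxy)methyl]-11,12,14-trimethoxy-18,19-dinorabieta-8,11,13-trien-20,7β-olide
Product: 21 6α-acetoxy-4α-[(benzyloxy)methyl]-11,12,14-trimethoxy-18,19-dinorabieta-8,11,13-trien-20,7β-olide
Conditions: mCPBA, TFA (cat.), CH2Cl2, 0 °C to rt
Reagents that add atoms: 3-chloroperbenzoic acid, O=C(OO)c1cccc(Cl)c1
Why: Baeyer–Villiger oxidation: in the Criegee intermediate the secondary carbon C6 migrates in preference to methyl and with retention, so the 6α-acetyl group becomes the 6α-acetate.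

Step 17
Reactants: 21 6α-acetoxy-4α-[(benzyloxy)methyl]-11,12,14-trimethoxy-18,19-dinorabieta-8,11,13-trien-20,7β-olide
Product: 22 6α-acetoxy-4α-(hydroxymethyl)-11,12,14-trimethoxy-18,19-dinorabieta-8,11,13-trien-20,7β-olide
Conditions: BCl3, pentamethylbenzene, CH2Cl2, −78 °C
Reagents that add atoms: none
Why: Lewis acid debenzylation: BCl3 cleaves the primary benzyl ether at −78 °C with pentamethylbenzene as benzyl cation scavenger, conditions that should leave the aryl methyl ethers, the acetate and the benzylic lactone intact and that avoid hydrogenolysis.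

Step 18
Reactants: 22 6α-acetoxy-4α-(hydroxymethyl)-11,12,14-trimethoxy-18,19-dinorabieta-8,11,13-trien-20,7β-olide
Product: 23 6α-acetoxy-4α-formyl-11,12,14-trimethoxy-18,19-dinorabieta-8,11,13-trien-20,7β-olide
Conditions: Dess–Martin periodinane, NaHCO3, CH2Cl2, rt
Reagents that add atoms: none
Why: Dess–Martin oxidation of the primary alcohol to the aldehyde; the C4–H centre may epimerise without consequence because it is enolised in the next step.

Step 19
Reactants: 23 6α-acetoxy-4α-formyl-11,12,14-trimethoxy-18,19-dinorabieta-8,11,13-trien-20,7β-olide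
Product: 24 6α-acetoxy-11,12,14-trimethoxy-19-oxoabieta-8,11,13-trien-20,7β-olide (4α-methyl, 4β-formyl)
Conditions: KOt-Bu (1.1 equiv), MeI, THF, −78 to 0 °C
Reagents that add atoms: iodomethane, CI
Why: Alkylation of the potassium enolate of the α-branched aldehyde: methyl iodide should approach C4 from the α face (equatorial attack), because the β face is blocked by the syn-axial C20 lactone carbonyl on C10, which places methyl 4α and the formyl group 4β as in podocarpate-type alkylations.

Step 20
Reactants: 24 6α-acetoxy-11,12,14-trimethoxy-19-oxoabieta-8,11,13-trien-20,7β-olide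
Product: 26 6α,19-dihydroxy-11,12,14-trimethoxyabieta-8,11,13-trien-20,7β-olide, via hydroxy aldehyde 25 (not isolated)
Conditions: K2CO3 (0.2 equiv), MeOH, 0 °C to rt; then NaBH4, 0 °C
Reagents that add atoms: none
Why: Mild methanolysis should remove the unhindered secondary acetate while the lactone, whose carbonyl sits on the quaternary C10, is untouched, and NaBH4 then reduces the non-enolisable neopentyl aldehyde to the C19 alcohol (carbonyl reduction).

Step 21
Reactants: 26 6α,19-dihydroxy-11,12,14-trimethoxyabieta-8,11,13-trien-20,7β-olide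
Product: 28 6α,12,19-trihydroxy-11,14-dioxoabieta-8,12-dien-20,7β-olide (target), via hydroxyhydroquinone 27 (not isolated)
Conditions: BBr3, CH2Cl2, −78 to 0 °C; then aq. NaHCO3, air, EtOAc, rt
Reagents that add atoms: none
Why: Lewis acid cleavage of the three aryl methyl ethers gives the 11,12,14-trihydroxyarene, a hydroxyhydroquinone that should autoxidise in air to the 12-hydroxy-11,14-quinone; no stereocentre is affected.

**Compound list**

1 | 1,2,4-trimethoxybenzene | COc1ccc(OC)c(OC)c1 | starting material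
2 | 2-(2,3,6-trimethoxyphenyl)propan-2-ol | COc1ccc(OC)c(C(C)(C)O)c1OC | intermediate
3 | 2-isopropyl-1,3,4-trimethoxybenzene | COc1ccc(OC)c(C(C)C)c1OC | intermediate
4 | 3-isopropyl-2,4,5-trimethoxybenzaldehyde | COc1cc(C=O)c(OC)c(C(C)C)c1OC | intermediate
5 | 1-(dimethoxymethyl)-3-isopropyl-2,4,5-trimethoxybenzene | COc1cc(C(OC)OC)c(OC)c(C(C)C)c1OC | intermediate
6 | 1-(dimethoxymethyl)-2-iodo-5-isopropyl-3,4,6-trimethoxybenzene | COc1c(I)c(C(OC)OC)c(OC)c(C(C)C)c1OC | intermediate
7 | tert-butyl 2-[2-(dimethoxymethyl)-4-isopropyl-3,5,6-trimethoxyphenyl]acetate | COc1c(CC(=O)OC(C)(C)C)c(C(OC)OC)c(OC)c(C(C)C)c1OC | intermediate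
8 | (R)-4-benzyl-2-oxazolidinone | O=C1N[C@H](Cc2ccccc2)CO1 | starting material
9 | 5-bromopentanoyl chloride | O=C(Cl)CCCCBr | starting material
10 | (4R)-4-benzyl-3-(5-bromopentanoyl)-1,3-oxazolidin-2-one | O=C(CCCCBr)N1[C@H](Cc2ccccc2)COC1=O | intermediate
11 | (4R)-4-benzyl-3-[(2S)-2-[(benzyloxy)methyl]-5-bromopentanoyl]-1,3-oxazolidin-2-one | O=C([C@H](COCc1ccccc1)CCCBr)N1[C@H](Cc2ccccc2)COC1=O | intermediate
12 | (2R)-2-[(benzyloxy)methyl]-5-bromopentan-1-ol | OC[C@H](COCc1ccccc1)CCCBr | intermediate
13 | (2S)-2-[(benzyloxy)methyl]-5-bromopentanal | O=C[C@H](COCc1ccccc1)CCCBr | intermediate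
14 | {[(2R)-2-(3-bromopropyl)but-3-en-1-yl]oxy}methylbenzene | C=C[C@H](COCc1ccccc1)CCCBr | intermediate
15 | tert-butyl (6R)-6-[(benzyloxy)methyl]-2-[2-(dimethoxymethyl)-4-isopropyl-3,5,6-trimethoxyphenyl]oct-7-enoate (C2 epimers) | COc1c(C(CCC[C@@H](COCc2ccccc2)C=C)C(=O)OC(C)(C)C)c(C(OC)OC)c(OC)c(C(C)C)c1OC | intermediate
16 | tert-butyl (6R,7E)-6-[(benzyloxy)methyl]-2-[2-(dimethoxymethyl)-4-isopropyl-3,5,6-trimethoxyphenyl]-9-oxodec-7-enoate (C2 epimers) | COc1c(C(CCC[C@@H](COCc2ccccc2)/C=C/C(C)=O)C(=O)OC(C)(C)C)c(C(OC)OC)c(OC)c(C(C)C)c1OC | intermediate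
17 | (6R,7E)-6-[(benzyloxy)methyl]-2-(2-formyl-4-isopropyl-3,5,6-trimethoxyphenyl)-9-oxodec-7-enoic acid (C2 epimers) | COc1c(C(CCC[C@@H](COCc2ccccc2)/C=C/C(C)=O)C(=O)O)c(C=O)c(OC)c(C(C)C)c1OC | intermediate
18 | 1-acetoxy-4-[(4R,5E)-4-[(benzyloxy)methyl]-7-oxooct-5-en-1-yl]-7-isopropyl-5,6,8-trimethoxyisochroman-3-one (C1 and C4 epimers) | CC(=O)OC1OC(=O)C(CCC[C@@H](COCc2ccccc2)/C=C/C(C)=O)c2c(OC)c(OC)c(C(C)C)c(OC)c12 | intermediate (not isolated)
19 | 4-[(4R,5E)-4-[(benzyloxy)methyl]-7-oxooct-5-en-1-yl]-7-isopropyl-5,6,8-trimethoxy-3H-2-benzopyran-3-one | O=C1OC=C2C(OC)=C(C(C)C)C(OC)=C(OC)C2=C1CCC[C@@H](COCc3ccccc3)/C=C/C(C)=O | intermediate (not isolated)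
20 | 6α-acetyl-4α-[(benzyloxy)methyl]-11,12,14-trimethoxy-18,19-dinorabieta-8,11,13-trien-20,7β-olide (4β-H, 5α-H) | CC(C)c1c(OC)c(OC)c2c(c1OC)[C@H]1OC(=O)[C@@]23CCC[C@@H](COCc4ccccc4)[C@@H]3[C@H]1C(C)=O | intermediate
21 | 6α-acetoxy-4α-[(benzyloxy)methyl]-11,12,14-trimethoxy-18,19-dinorabieta-8,11,13-trien-20,7β-olide | CC(C)c1c(OC)c(OC)c2c(c1OC)[C@H]1OC(=O)[C@@]23CCC[C@@H](COCc4ccccc4)[C@@H]3[C@H]1OC(C)=O | intermediate
22 | 6α-acetoxy-4α-(hydroxymethyl)-11,12,14-trimethoxy-18,19-dinorabieta-8,11,13-trien-20,7β-olide | CC(C)c1c(OC)c(OC)c2c(c1OC)[C@H]1OC(=O)[C@@]23CCC[C@@H](CO)[C@@H]3[C@H]1OC(C)=O | intermediate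
23 | 6α-acetoxy-4α-formyl-11,12,14-trimethoxy-18,19-dinorabieta-8,11,13-trien-20,7β-olide | CC(C)c1c(OC)c(OC)c2c(c1OC)[C@H]1OC(=O)[C@@]23CCC[C@@H](C=O)[C@@H]3[C@H]1OC(C)=O | intermediate
24 | 6α-acetoxy-11,12,14-trimethoxy-19-oxoabieta-8,11,13-trien-20,7β-olide | CC(C)c1c(OC)c(OC)c2c(c1OC)[C@H]1OC(=O)[C@@]23CCC[C@](C)(C=O)[C@@H]3[C@H]1OC(C)=O | intermediate
25 | 6α-hydroxy-11,12,14-trimethoxy-19-oxoabieta-8,11,13-trien-20,7β-olide | CC(C)c1c(OC)c(OC)c2c(c1OC)[C@H]1OC(=O)[C@@]23CCC[C@](C)(C=O)[C@@H]3[C@H]1O | intermediate (not isolated)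
26 | 6α,19-dihydroxy-11,12,14-trimethoxyabieta-8,11,13-trien-20,7β-olide | CC(C)c1c(OC)c(OC)c2c(c1OC)[C@H]1OC(=O)[C@@]23CCC[C@](C)(CO)[C@@H]3[C@H]1O | intermediate
27 | 6α,11,12,14,19-pentahydroxyabieta-8,11,13-trien-20,7β-olide | CC(C)c1c(O)c(O)c2c(c1O)[C@H]1OC(=O)[C@@]23CCC[C@](C)(CO)[C@@H]3[C@H]1O | intermediate (not isolated)
28 | 6α,12,19-trihydroxy-11,14-dioxoabieta-8,12-dien-20,7β-olide | CC(C)C1=C(O)C(=O)C2=C(C1=O)[C@H]1OC(=O)[C@@]23CCC[C@](C)(CO)[C@@H]3[C@H]1O | target

**Step count.** 21 steps in total. The longest linear sequence is 16 steps (steps 1–6 and 12–21); the chain fragment (steps 7–11) joins at step 12.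

**Steps most likely to fail, with fallbacks**

1. Step 15. The o-quinoid pyranone may dimerise or polymerise faster than it cyclises, or facial control by the C4 centre may be eroded at 140 °C. The fallback sets out from 16 and replaces the pyranone by a photoenol. PPTS in wet acetone should hydrolyse only the aryl dimethyl acetal to give tert-butyl (6R,7E)-6-[(benzyloxy)methyl]-2-(2-formyl-4-isopropyl-3,5,6-trimethoxyphenyl)-9-oxodec-7-enoate F1. Irradiation at 365 nm in degassed toluene photoenolises the o-alkylbenzaldehyde (1,5-hydrogen shift from C10–H) to a hydroxy-o-quinodimethane, which should undergo the same intramolecular [4+2] addition to the enone and give tert-butyl 6α-acetyl-4α-[(benzyloxy)methyl]-7-hydroxy-11,12,14-trimethoxy-18,19-dinorabieta-8,11,13-trien-20-oate F2. TFA in CH2Cl2 then cleaves the tert-butyl ester and ionises the benzylic C7–OH, so that the C20 acid closes the 20,7β-lactone; this returns the route to 20.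

2. Step 19. The hindered aldehyde enolate may undergo O-methylation, or react sluggishly, instead of C-methylation. The fallback sets out from 23 and delivers the methyl carbon by cyclopropanation. TBSOTf and Et3N should give the silyl enol ether 6α-acetoxy-4-[(tert-butyldimethylsilyloxy)methylene]-11,12,14-trimethoxy-18,19-dinorabieta-8,11,13-trien-20,7β-olide F3. Simmons–Smith cyclopropanation (Et2Zn, CH2I2) from the open α face gives 6α-acetoxy-19-(tert-butyldimethylsilyloxy)-11,12,14-trimethoxy-18,19-cycloabieta-8,11,13-trien-20,7β-olide F4. TsOH in wet THF opens the siloxycyclopropane at the C18–C19 bond to the 4α-methyl-4β-formyl compound, which returns the route to 24.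

3. Step 21. BBr3 may ionise the benzylic C7–O lactone bond, or promote translactonisation toward the C19 hydroxyl, before all three ethers are cleaved. The fallback sets out from 26 and uses oxidative demethylation. (NH4)2Ce(NO3)6 in MeCN/H2O at 0 °C should oxidise the para-related 11- and 14-methoxy groups to the quinone 6α,19-dihydroxy-12-methoxy-11,14-dioxoabieta-8,12-dien-20,7β-olide F5. Dilute aqueous HClO4 in THF then hydrolyses the vinylogous ester at C12, which comes back to the route at 28.

**Further compounds**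

F1 | step 15 | tert-butyl (6R,7E)-6-[(benzyloxy)methyl]-2-(2-formyl-4-isopropyl-3,5,6-trimethoxyphenyl)-9-oxodec-7-enoate | COc1c(C(CCC[C@@H](COCc2ccccc2)/C=C/C(C)=O)C(=O)OC(C)(C)C)c(C=O)c(OC)c(C(C)C)c1OC
F2 | step 15 | tert-butyl 6α-acetyl-4α-[(benzyloxy)methyl]-7-hydroxy-11,12,14-trimethoxy-18,19-dinorabieta-8,11,13-trien-20-oate (C7 epimers) | CC(C)c1c(OC)c(OC)c2c(c1OC)C(O)[C@H](C(C)=O)[C@H]1[C@H](COCc3ccccc3)CCC[C@]21C(=O)OC(C)(C)C
F3 | step 19 | 6α-acetoxy-4-[(tert-butyldimethylsilyloxy)methylene]-11,12,14-trimethoxy-18,19-dinorabieta-8,11,13-trien-20,7β-olide | CC(C)c1c(OC)c(OC)c2c(c1OC)[C@H]1OC(=O)[C@@]23CCCC(=CO[Si](C)(C)C(C)(C)C)[C@@H]3[C@H]1OC(C)=O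
F4 | step 19 | 6α-acetoxy-19-(tert-butyldimethylsilyloxy)-11,12,14-trimethoxy-18,19-cycloabieta-8,11,13-trien-20,7β-olide | CC(C)c1c(OC)c(OC)c2c(c1OC)[C@H]1OC(=O)[C@@]23CCC[C@@]4(CC4O[Si](C)(C)C(C)(C)C)[C@@H]3[C@H]1OC(C)=O
F5 | step 21 | 6α,19-dihydroxy-12-methoxy-11,14-dioxoabieta-8,12-dien-20,7β-olide | CC(C)C1=C(OC)C(=O)C2=C(C1=O)[C@H]1OC(=O)[C@@]23CCC[C@](C)(CO)[C@@H]3[C@H]1O
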